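The disconnection on which everything rests is the C1–C6 bond of the benzoic acid ring (C1 bears the carboxyl, C6 the tridecyl chain), which is retrosynthetically an aldol bond within a linear tetracarbonyl chain. In one operation a mild amine base closes this carbocycle from an acyclic dioxinone, expels water and hands over the 2,4-dioxygenated benzene ring as a benzodioxinone in which the carboxyl and the C2 oxygen are tied up together. The precursor is a 2,2-dimethyl-dioxinone whose C6 substituent is a heptadecyl chain with ketones at chain C2 and C4 and both (S)-carbinol centres (chain C6 and C16) as silyl ethers. Those ethers are later exchanged directly for acetates.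

Key step: step 10

Remark on the chemistry: the side chain of the arene is numbered C1'–C13' from the ring. A free C2' hydroxyl beside the resorcylate carbonyl is assumed to close readily to a 3,4-dihydroisocoumarin. The silyl ethers are therefore swapped for acetates without a free-alcohol stage, and the chain acid is used as its Weinreb amide.

Step 1
Reactants: 1 (S)-propylene oxide; 2 10-bromodec-1-ene
Product: 4 (S)-tridec-12-en-2-ol, via dec-9-enylmagnesium bromide 3 (not isolated)
Conditions: Mg, THF, rt → 40 °C; then CuI (10 mol %), 1, THF, −30 → 0 °C; aq. NH4Cl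
Reagents that add atoms: none
Why: Copper-catalysed Grignard opening of a terminal epoxide, in which the organocopper species attacks the unsubstituted CH2 in SN2 fashion, so the stereocentre of 1 is not touched and its (S) configuration becomes C2 of 4.

Step 2
Reactants: 4 (S)-tridec-12-en-2-ol
Product: 5 (S)-tert-butyldimethyl(tridec-12-en-2-yloxy)silane
Conditions: TBSCl, imidazole, DMF, rt
Reagents that add atoms: tert-butyldimethylsilyl chloride, CC(C)(C)[Si](C)(C)Cl
Why: Standard imidazole-promoted silylation of a secondary alcohol (Corey protocol), which masks the hydroxyl for the oxidative and carbanion steps that follow without touching the stereocentre.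

Step 3
Reactants: 5 (S)-tert-butyldimethyl(tridec-12-en-2-yloxy)silane
Product: 7 (S)-11-(tert-butyldimethylsilyloxy)dodecanoic acid, via (S)-11-(tert-butyldimethylsilyloxy)dodecanal 6 (not isolated)
Conditions: O3, CH2Cl2, −78 °C; Me2S, −78 °C → rt; concentrate; NaClO2, NaH2PO4, 2-methylbut-2-ene, t-BuOH/H2O, rt
Reagents that add atoms: ozone, [O-][O+]=O; sodium chlorite, [Na+].[O-]Cl=O
Why: Ozonolysis of the terminal alkene with reductive work-up gives the aldehyde, which Pinnick oxidation (chlorite with a hypochlorite scavenger) converts to the acid under buffered conditions that a secondary silyl ether tolerates.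

Step 4
Reactants: 7 (S)-11-(tert-butyldimethylsilyloxy)dodecanoic acid; 8 Meldrum's acid (2,2-dimethyl-1,3-dioxane-4,6-dione)
Product: 10 methyl (13S)-13-(tert-butyldimethylsilyloxy)-3-oxotetradecanoate, via acyl Meldrum's acid 9 (not isolated)
Conditions: DCC, DMAP, CH2Cl2, 0 °C → rt; filter, concentrate; MeOH, reflux
Reagents that add atoms: methanol, CO
Why: Carbodiimide C-acylation of Meldrum's acid followed by methanolysis, in which the acyl Meldrum's acid fragments to an acyl ketene that methanol traps while acetone and CO2 leave (Oikawa–Yonemitsu β-keto ester synthesis).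

Step 5
Reactants: 10 methyl (13S)-13-(tert-butyldimethylsilyloxy)-3-oxotetradecanoate
Product: 11 methyl (3S,13S)-13-(tert-butyldimethylsilyloxy)-3-hydroxytetradecanoate
Conditions: H2 (4 atm), RuCl2[(S)-BINAP](dmf)n (0.5 mol %), MeOH, 50 °C
Reagents that add atoms: none
Why: Noyori asymmetric hydrogenation, in which the β-keto ester chelates the divalent ruthenium centre and the (S)-BINAP ligand directs hydride to one carbonyl face, which for simple 3-oxoalkanoates gives the (3S) alcohol under pure catalyst control, the remote C13 centre being a spectator.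

Step 6
Reactants: 11 methyl (3S,13S)-13-(tert-butyldimethylsilyloxy)-3-hydroxytetradecanoate
Product: 12 methyl (3S,13S)-3,13-bis(tert-butyldimethylsilyloxy)tetradecanoate
Conditions: TBSCl, imidazole, DMF, rt
Reagents that add atoms: tert-butyldimethylsilyl chloride, CC(C)(C)[Si](C)(C)Cl
Why: Silylation of the β-hydroxy ester under mild imidazole conditions that cause neither retro-aldol cleavage nor elimination, so the new (3S) centre is retained.

Step 7
Reactants: 12 methyl (3S,13S)-3,13-bis(tert-butyldimethylsilyloxy)tetradecanoate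
Product: 13 (3S,13S)-3,13-bis(tert-butyldimethylsilyloxy)-N-methoxy-N-methyltetradecanamide
Conditions: MeNHOMe·HCl, i-PrMgCl, THF, −20 → 0 °C
Reagents that add atoms: N,O-dimethylhydroxylamine hydrochloride, CNOC.Cl
Why: Weinreb amide formation by acyl substitution of the methyl ester with the chloromagnesium amide generated in the flask, run cold so that the β-silyloxy group is not eliminated.

Step 8
Reactants: 14 2,2,6-trimethyl-4H-1,3-dioxin-4-one
Product: 16 2,2-dimethyl-6-(2-oxopropyl)-4H-1,3-dioxin-4-one, via lithium dienolate 15 (not isolated)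
Conditions: LiN(SiMe3)2 (1.0 equiv), THF, −78 °C; AcCl (0.5 equiv), −78 °C; aq. NH4Cl
Reagents that add atoms: acetyl chloride, CC(Cl)=O
Why: γ-Deprotonation of the dioxinone methyl group gives the lithium dienolate, which is C-acylated at its exocyclic carbon by acetyl chloride (vinylogous Claisen-type acylation), the second equivalent of enolate taking up the more acidic product.

Step 9
Reactants: 16 2,2-dimethyl-6-(2-oxopropyl)-4H-1,3-dioxin-4-one; 13 (3S,13S)-3,13-bis(tert-butyldimethylsilyloxy)-N-methoxy-N-methyltetradecanamide
Product: 18 6-[(6S,16S)-6,16-bis(tert-butyldimethylsilyloxy)-2,4-dioxoheptadecyl]-2,2-dimethyl-4H-1,3-dioxin-4-one, via dilithium dianion 17 (not isolated)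
Conditions: 16 (2.0 equiv), LiN(i-Pr)2 (4.2 equiv), THF, −78 °C; then 13 (1.0 equiv), −78 → −40 °C; aq. NH4Cl
Reagents that add atoms: none
Why: Claisen-type acylation of a 1,3-dicarbonyl dianion, in which the terminal, last-formed and most nucleophilic carbon attacks the Weinreb amide, whose chelated tetrahedral adduct survives until the quench and so prevents over-addition, while the low temperature suppresses enolisation of the amide and loss of the β-silyloxy group.

Step 10
Reactants: 18 6-[(6S,16S)-6,16-bis(tert-butyldimethylsilyloxy)-2,4-dioxoheptadecyl]-2,2-dimethyl-4H-1,3-dioxin-4-one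
Product: 20 5-[(2S,12S)-2,12-bis(tert-butyldimethylsilyloxy)tridecyl]-7-hydroxy-2,2-dimethyl-4H-1,3-benzodioxin-4-one, via aldol adduct 19 (not isolated)
Conditions: Et3N (5 equiv), CH2Cl2, rt
Reagents that add atoms: none
Why: Et3N reversibly removes a proton from side-chain C1, giving a dienolate that runs through dioxinone C6 and C5 to the ring carbonyl; its α-carbon (dioxinone C5, the future arene C1) adds to the C4 ketone (future arene C6) to give the cyclic β-hydroxy ketone 19, which loses water by E1cB and tautomerises at the remaining C2 ketone to the phenol. The closest known reaction type is the base-mediated biomimetic aromatisation of diketo-dioxinones to isopropylidene-protected resorcylates, an intramolecular vinylogous aldol condensation. The single ring is closed in the 6-(enolexo)-exo-trig mode. No stereocentre is created in the product, since the carbinol centre of 19 is erased on dehydration, and the silyloxy centres at C2' and C12' lie outside the reacting array and are untouched. The step needs C-cyclisation onto the C4 ketone in preference to O-cyclisation to a pyranone and to E1cB loss of the chain C6 silyloxy group. The first is secured because the carboxyl terminus is locked in the dioxinone as a poorly electrophilic vinylogous carbonate, so only the six-membered carbocycle can form and aromatisation makes it irreversible; the second because the weak amine base touches only methylenes flanked by two carbonyl groups and silanolate is a poor leaving group.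

Step 11
Reactants: 20 5-[(2S,12S)-2,12-bis(tert-butyldimethylsilyloxy)tridecyl]-7-hydroxy-2,2-dimethyl-4H-1,3-benzodioxin-4-one
Product: 21 benzyl 6-[(2S,12S)-2,12-bis(tert-butyldimethylsilyloxy)tridecyl]-2,4-dihydroxybenzoate
Conditions: BnOH (5 equiv), NaH (3.5 equiv), THF, 0 °C → rt; aq. NH4Cl
Reagents that add atoms: benzyl alcohol, OCc1ccccc1
Why: Alkoxide transesterification of a salicylate acetonide, in which sodium benzyl oxide adds to the benzodioxinone carbonyl, the ring opens and the hemiketal alkoxide sheds acetone, giving the benzyl ester and the free C2 phenol, with the silyl ethers stable to alkoxide.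

Step 12
Reactants: 21 benzyl 6-[(2S,12S)-2,12-bis(tert-butyldimethylsilyloxy)tridecyl]-2,4-dihydroxybenzoate
Product: 22 benzyl 2,4-diacetoxy-6-[(2S,12S)-2,12-diacetoxytridecyl]benzoate
Conditions: Ac2O (10 equiv), Cu(OTf)2 (5 mol %), CH2Cl2, 0 °C → rt
Reagents that add atoms: acetic anhydride, CC(=O)OC(C)=O
Why: Lewis acid-catalysed direct silyl ether to acetate exchange, in which Cu(OTf)2-activated acetic anhydride acylates the ether oxygen and the silyl group leaves as silyl acetate, so the C–O bonds at C2' and C12' are never broken (configuration retained) and no free C2' alcohol appears that could lactonise onto the ester, while both phenols are acetylated in the same flask.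

Step 13
Reactants: 22 benzyl 2,4-diacetoxy-6-[(2S,12S)-2,12-diacetoxytridecyl]benzoate
Product: 23 benzyl 6-[(2S,12S)-2,12-diacetoxytridecyl]-2,4-dihydroxybenzoate
Conditions: pyrrolidine (2.5 equiv), CH2Cl2, 0 °C → rt
Reagents that add atoms: none
Why: Chemoselective aminolysis, since aryl acetates, with a phenoxide leaving group, are cleaved by pyrrolidine far faster than secondary alkyl acetates or the hindered, electron-rich benzyl benzoate.

Step 14
Reactants: 23 benzyl 6-[(2S,12S)-2,12-diacetoxytridecyl]-2,4-dihydroxybenzoate
Product: 24 6-[(2S,12S)-2,12-diacetoxytridecyl]-2,4-dihydroxybenzoic acid (CNP0203944.2)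
Conditions: H2 (1 atm), 10% Pd/C, EtOAc, rt
Reagents that add atoms: none
Why: Catalytic hydrogenolysis of the benzylic C–O bond of the ester on palladium, under neutral conditions at room temperature that leave the alkyl acetates, the non-benzylic C2' centre and the decarboxylation-prone salicylic acid intact.

Compound list
1 | (S)-propylene oxide | C[C@H]1CO1 | starting material
2 | 10-bromodec-1-ene | BrCCCCCCCCC=C | starting material
3 | dec-9-enylmagnesium bromide | C=CCCCCCCCC[Mg]Br | intermediate (not isolated)
4 | (S)-tridec-12-en-2-ol | C[C@H](O)CCCCCCCCCC=C | intermediate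
5 | (S)-tert-butyldimethyl(tridec-12-en-2-yloxy)silane | C[C@H](O[Si](C)(C)C(C)(C)C)CCCCCCCCCC=C | intermediate
6 | (S)-11-(tert-butyldimethylsilyloxy)dodecanal | C[C@H](O[Si](C)(C)C(C)(C)C)CCCCCCCCCC=O | intermediate (not isolated)
7 | (S)-11-(tert-butyldimethylsilyloxy)dodecanoic acid | C[C@H](O[Si](C)(C)C(C)(C)C)CCCCCCCCCC(=O)O | intermediate
8 | Meldrum's acid (2,2-dimethyl-1,3-dioxane-4,6-dione) | CC1(C)OC(=O)CC(=O)O1 | starting material
9 | 5-[(11S)-11-(tert-butyldimethylsilyloxy)-1-hydroxydodecylidene]-2,2-dimethyl-1,3-dioxane-4,6-dione (acyl Meldrum's acid, enol form) | C[C@H](O[Si](C)(C)C(C)(C)C)CCCCCCCCCC(O)=C1C(=O)OC(C)(C)OC1=O | intermediate (not isolated)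
10 | methyl (13S)-13-(tert-butyldimethylsilyloxy)-3-oxotetradecanoate | C[C@H](O[Si](C)(C)C(C)(C)C)CCCCCCCCCC(=O)CC(=O)OC | intermediate
11 | methyl (3S,13S)-13-(tert-butyldimethylsilyloxy)-3-hydroxytetradecanoate | C[C@H](O[Si](C)(C)C(C)(C)C)CCCCCCCCC[C@H](O)CC(=O)OC | intermediate
12 | methyl (3S,13S)-3,13-bis(tert-butyldimethylsilyloxy)tetradecanoate | C[C@H](O[Si](C)(C)C(C)(C)C)CCCCCCCCC[C@H](O[Si](C)(C)C(C)(C)C)CC(=O)OC | intermediate
13 | (3S,13S)-3,13-bis(tert-butyldimethylsilyloxy)-N-methoxy-N-methyltetradecanamide | C[C@H](O[Si](C)(C)C(C)(C)C)CCCCCCCCC[C@H](O[Si](C)(C)C(C)(C)C)CC(=O)N(C)OC | intermediate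
14 | 2,2,6-trimethyl-4H-1,3-dioxin-4-one | CC1=CC(=O)OC(C)(C)O1 | starting material
15 | lithium dienolate of 14 (6-methylene-4-lithiooxy-2,2-dimethyl-6H-1,3-dioxine) | C=C1C=C(O[Li])OC(C)(C)O1 | intermediate (not isolated)
16 | 2,2-dimethyl-6-(2-oxopropyl)-4H-1,3-dioxin-4-one | CC(=O)CC1=CC(=O)OC(C)(C)O1 | intermediate
17 | dilithium dianion of 16 (bis-enolate, drawn O-lithiated) | C=C(O[Li])C=C1C=C(O[Li])OC(C)(C)O1 | intermediate (not isolated)
18 | 6-[(6S,16S)-6,16-bis(tert-butyldimethylsilyloxy)-2,4-dioxoheptadecyl]-2,2-dimethyl-4H-1,3-dioxin-4-one (keto form drawn; enol tautomers expected) | C[C@H](O[Si](C)(C)C(C)(C)C)CCCCCCCCC[C@H](O[Si](C)(C)C(C)(C)C)CC(=O)CC(=O)CC1=CC(=O)OC(C)(C)O1 | intermediate (precursor of the key step)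
19 | 5-[(2S,12S)-2,12-bis(tert-butyldimethylsilyloxy)tridecyl]-5-hydroxy-2,2-dimethyl-5,8-dihydro-4H-1,3-benzodioxine-4,7(6H)-dione (aldol adduct, both C5 epimers) | C[C@H](O[Si](C)(C)C(C)(C)C)CCCCCCCCC[C@H](O[Si](C)(C)C(C)(C)C)CC1(O)CC(=O)CC2=C1C(=O)OC(C)(C)O2 | intermediate (not isolated)
20 | 5-[(2S,12S)-2,12-bis(tert-butyldimethylsilyloxy)tridecyl]-7-hydroxy-2,2-dimethyl-4H-1,3-benzodioxin-4-one | C[C@H](O[Si](C)(C)C(C)(C)C)CCCCCCCCC[C@H](O[Si](C)(C)C(C)(C)C)Cc1cc(O)cc2OC(C)(C)OC(=O)c12 | intermediate (product of the key step)
21 | benzyl 6-[(2S,12S)-2,12-bis(tert-butyldimethylsilyloxy)tridecyl]-2,4-dihydroxybenzoate | C[C@H](O[Si](C)(C)C(C)(C)C)CCCCCCCCC[C@H](O[Si](C)(C)C(C)(C)C)Cc1cc(O)cc(O)c1C(=O)OCc1ccccc1 | intermediate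
22 | benzyl 2,4-diacetoxy-6-[(2S,12S)-2,12-diacetoxytridecyl]benzoate | C[C@H](OC(C)=O)CCCCCCCCC[C@H](OC(C)=O)Cc1cc(OC(C)=O)cc(OC(C)=O)c1C(=O)OCc1ccccc1 | intermediate
23 | benzyl 6-[(2S,12S)-2,12-diacetoxytridecyl]-2,4-dihydroxybenzoate | C[C@H](OC(C)=O)CCCCCCCCC[C@H](OC(C)=O)Cc1cc(O)cc(O)c1C(=O)OCc1ccccc1 | intermediate
24 | 6-[(2S,12S)-2,12-diacetoxytridecyl]-2,4-dihydroxybenzoic acid | CC(=O)O[C@@H](CCCCCCCCC[C@H](C)OC(C)=O)Cc1cc(O)cc(O)c1C(=O)O | target

Total step count: 14. Longest linear sequence: 13 steps (steps 1–7 and 9–14, from 1 and 2); step 8 is a one-step side branch.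

Steps most likely to fail

Step 9. The basic dianion may deprotonate the Weinreb amide instead of adding to it, which would return the amide or lead to E1cB loss of silanol. The fallback replaces acyl transfer by aldol addition and oxidation. It sets out from 13, which i-Bu2AlH (THF, −78 °C) should reduce to (3S,13S)-3,13-bis(tert-butyldimethylsilyloxy)tetradecanal F1. The aldehyde is far more electrophilic than the amide and should be captured by dianion 17 at −78 °C to give 6-[(6S,16S)-6,16-bis(tert-butyldimethylsilyloxy)-4-hydroxy-2-oxoheptadecyl]-2,2-dimethyl-4H-1,3-dioxin-4-one F2 as a mixture of C4 epimers. Oxidation with Dess–Martin periodinane (CH2Cl2, NaHCO3, 0 °C) should then give the diketone, and the route is rejoined at 18.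

Step 10. The cyclisation may stall at the aldol adduct, or the open chain may divert to O-cyclised or eliminated material before the carbocycle forms. The fallback opens the dioxinone before ring closure. It sets out from 18, which on heating with benzyl alcohol in toluene at 110 °C should lose acetone by retro-[4+2] fragmentation to an acyl ketene that the alcohol traps, giving benzyl (9S,19S)-9,19-bis(tert-butyldimethylsilyloxy)-3,5,7-trioxoicosanoate F3. Treatment with Cs2CO3 in CH2Cl2/i-PrOH followed by mild acidification (AcOH) should bring about the same C2–C7 aldol condensation and aromatisation. The route is rejoined at 21, so that step 11 is no longer needed.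

Step 12. The silyl–acyl exchange may remain incomplete at the hindered secondary positions, or the Lewis acid may erode the benzyl ester. The fallback separates deprotection from acylation. It sets out from 21, which HF·pyridine buffered with excess pyridine (THF, 0 °C) should convert, without alkoxide formation, to benzyl 2,4-dihydroxy-6-[(2S,12S)-2,12-dihydroxytridecyl]benzoate F4. This diol would be kept cold, not chromatographed, and acetylated at once with Ac2O, pyridine and DMAP in CH2Cl2 so that acylation of the C2' hydroxyl outruns lactonisation. The route is rejoined at 22.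

Further compounds
F1 | step 9 | (3S,13S)-3,13-bis(tert-butyldimethylsilyloxy)tetradecanal | C[C@H](O[Si](C)(C)C(C)(C)C)CCCCCCCCC[C@H](O[Si](C)(C)C(C)(C)C)CC=O
F2 | step 9 | 6-[(6S,16S)-6,16-bis(tert-butyldimethylsilyloxy)-4-hydroxy-2-oxoheptadecyl]-2,2-dimethyl-4H-1,3-dioxin-4-one (C4 epimers) | C[C@H](O[Si](C)(C)C(C)(C)C)CCCCCCCCC[C@H](O[Si](C)(C)C(C)(C)C)CC(O)CC(=O)CC1=CC(=O)OC(C)(C)O1
F3 | step 10 | benzyl (9S,19S)-9,19-bis(tert-butyldimethylsilyloxy)-3,5,7-trioxoicosanoate | C[C@H](O[Si](C)(C)C(C)(C)C)CCCCCCCCC[C@H](O[Si](C)(C)C(C)(C)C)CC(=O)CC(=O)CC(=O)CC(=O)OCc1ccccc1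
F4 | step 12 | benzyl 2,4-dihydroxy-6-[(2S,12S)-2,12-dihydroxytridecyl]benzoate | C[C@H](O)CCCCCCCCC[C@H](O)Cc1cc(O)cc(O)c1C(=O)OCc1ccccc1
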